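## Retrosynthetic overview

1. Target 19 comes from its tris-silyl ether 18 by desilylation. 18 comes from terminal alkyne 13 and diaryl ynone 7 in one flask, a formal (3+2) annulation.
2. In that flask 13 is oxidised at its terminal carbon to lithium ynolate 15, the three-atom unit C3–C2–O. A [2+2] addition to the C4 ketone of 7 and a 4π ring opening give C3=C4 and the carboxylate, and Ag(I) then closes O1–C5 5-exo-dig.
3. Enabling feature: in the furan-2(5H)-one ring, O1–C5(=CH–aryl) is a masked aryl alkyne plus a carboxyl O–H, and C2(=O)–C3=C4(aryl) is a masked aryl ketone plus an ynolate. The carbinol carbon on C3 is therefore the propargylic carbon of a 1-arylpropargyl alcohol. The 3-bromo-4-hydroxyphenyl rings on C4 and on the exocyclic CH are identical, so 7 comes from one aldehyde used twice.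
4. 13 comes from catalytic asymmetric alkynylation of aldehyde 8, which sets the only stereocentre. 7 comes from aldehyde 2 plus alkyne 4 (itself made from 2), followed by oxidation.
5. Ring order: a transient four-membered oxetene forms first, then the butenolide, which is the only ring built. The three arenes are bought.

Key step: step 8

Assumption: (R,R)-ProPhenol is taken to deliver the alkynyl group to the Re face of 8, as in its other zinc-mediated aldehyde additions. The configuration of 11 is to be checked by Mosher esters, and the (S,S)-ligand is used with no other change if the sense is opposite.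

## Route

Step 1
Reactants: 1 3-bromo-4-hydroxybenzaldehyde
Product: 2 3-bromo-4-[(triisopropylsilyl)oxy]benzaldehyde
Conditions: TIPSCl, imidazole, DMF, 0 °C → rt
Reagents that add atoms: triisopropylsilyl chloride, CC(C)[Si](Cl)(C(C)C)C(C)C
Why: Imidazole-promoted silyl ether formation on a phenol, with the bulky TIPS group chosen because an o-bromophenyl silyl ether must later survive lithium amides and tert-butoxide.

Step 2
Reactants: 2 3-bromo-4-[(triisopropylsilyl)oxy]benzaldehyde
Product: 4 (2-bromo-4-ethynylphenoxy)triisopropylsilane, via diazoalkene 3 (not isolated)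
Conditions: TMSCHN2, LDA, THF, −78 °C; then 2, −78 °C → rt; H2O
Reagents that add atoms: trimethylsilyldiazomethane, C[Si](C)(C)C=[N+]=[N-]
Why: The Colvin rearrangement (Peterson-type loss of Me3SiOLi, loss of N2, 1,2-H shift of the alkylidene carbene) turns aryl aldehydes into terminal alkynes with an amide base only, so no Br/Li exchange and no methanolysis of the aryl silyl ether should occur.

Step 3
Reactants: 4 (2-bromo-4-ethynylphenoxy)triisopropylsilane; 2 3-bromo-4-[(triisopropylsilyl)oxy]benzaldehyde
Product: 6 rac-1,3-bis{3-bromo-4-[(triisopropylsilyl)oxy]phenyl}prop-2-yn-1-ol, via lithium acetylide 5 (not isolated)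
Conditions: LDA, THF, −78 °C; then 2, −78 → 0 °C; H2O
Reagents that add atoms: none
Why: This is a 1,2-addition of a lithium acetylide to an aldehyde, in which LDA removes the alkyne C–H far faster than it touches the aryl bromides, and the new carbinol centre is left racemic because step 4 destroys it.

Step 4
Reactants: 6 rac-1,3-bis{3-bromo-4-[(triisopropylsilyl)oxy]phenyl}prop-2-yn-1-ol
Product: 7 1,3-bis{3-bromo-4-[(triisopropylsilyl)oxy]phenyl}prop-2-yn-1-one
Conditions: activated MnO2, CH2Cl2, rt
Reagents that add atoms: none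
Why: MnO2 oxidation of a benzylic and propargylic alcohol is selective for such activated carbinols and leaves silyl ethers, aryl bromides and the alkyne untouched.

Step 5
Reactants: 8 3,5-dibromo-4-methoxybenzaldehyde; 9 ethynyltrimethylsilane
Product: 11 (S)-1-(3,5-dibromo-4-methoxyphenyl)-3-(trimethylsilyl)prop-2-yn-1-ol, via alkynylzinc 10 (not isolated)
Conditions: Me2Zn, (R,R)-ProPhenol (20 mol %), Ph3P=O (40 mol %), toluene, 0–4 °C; H2O
Reagents that add atoms: none
Why: In this catalytic asymmetric zinc alkynylation of an aryl aldehyde, the dinuclear zinc–ProPhenol complex binds aldehyde and alkynyl group side by side and delivers the alkynyl to the Re face, which sets the only stereocentre of the target.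

Step 6
Reactants: 11 (S)-1-(3,5-dibromo-4-methoxyphenyl)-3-(trimethylsilyl)prop-2-yn-1-ol
Product: 12 (R)-1-(3,5-dibromo-4-methoxyphenyl)prop-2-yn-1-ol
Conditions: K2CO3 (cat.), MeOH, 0 °C → rt
Reagents that add atoms: none
Why: Base-catalysed methanolytic protodesilylation of an alkynylsilane touches no bond at the stereocentre, and the descriptor changes from S to R only because ethynyl ranks below aryl.

Step 7
Reactants: 12 (R)-1-(3,5-dibromo-4-methoxyphenyl)prop-2-yn-1-ol
Product: 13 (R)-tert-butyl{[1-(3,5-dibromo-4-methoxyphenyl)prop-2-yn-1-yl]oxy}dimethylsilane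
Conditions: TBSCl, imidazole, DMF, rt
Reagents that add atoms: tert-butyldimethylsilyl chloride, CC(C)(C)[Si](C)(C)Cl
Why: Silyl ether formation keeps the carbinol oxygen from oxa-Michael addition to the ynone and from cyclising onto the alkyne in step 8.

Step 8
Reactants: 13 (R)-tert-butyl{[1-(3,5-dibromo-4-methoxyphenyl)prop-2-yn-1-yl]oxy}dimethylsilane; 7 1,3-bis{3-bromo-4-[(triisopropylsilyl)oxy]phenyl}prop-2-yn-1-one
Product: 18 (5Z)-3-{(S)-[(tert-butyldimethylsilyl)oxy](3,5-dibromo-4-methoxyphenyl)methyl}-4-{3-bromo-4-[(triisopropylsilyl)oxy]phenyl}-5-({3-bromo-4-[(triisopropylsilyl)oxy]phenyl}methylidene)furan-2(5H)-one, via lithium acetylide 14 (not isolated), via lithium ynolate 15 (not isolated), via oxetene enolate 16 (not isolated), via enynoic acid 17 (not isolated)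
Conditions: LiHMDS (2.1 equiv), t-BuOOH (1.0 equiv, in decane), THF, −78 → 0 °C; then 7, −78 °C → rt; then AcOH, AgNO3 (10 mol %), THF–MeOH, rt, dark, same flask
Reagents that add atoms: tert-butyl hydroperoxide, CC(C)(C)OO
Why: Proposed new method: a one-flask formal (3+2) annulation in which acetylide 14 is oxidised by t-BuOOLi to ynolate 15, 15 adds to the ketone C=O of 7 in a [2+2] sense to give β-lactone enolate 16, thermal conrotatory 4π ring opening of 16 creates the C3=C4 bond and the carboxylate, and after acidification Ag(I) activates the alkyne of 17 for attack of a carboxyl oxygen on C5. The closest known reaction types are the torquoselective olefination of ketones and of alkynoate esters with lithium ynolates and the silver-catalysed lactonisation of 3,5-diaryl-(Z)-2-en-4-ynoic acids; new are the aryl alkynyl ketone as acceptor, an ynolate that carries a silyloxy stereocentre, and the telescoping of both events. The four-membered oxetene ring of 16 closes by [2+2] cycloaddition and is opened again, and the butenolide, the only ring that is kept, closes 5-exo-dig. No new sp3 stereocentre survives (the quaternary carbon of 16 becomes sp2 and no bond to the carbinol carbon of 13 is touched, so its configuration is carried through), the C3=C4 geometry is set by torquoselectivity, the slim π-accepting alkynyl group turning inward towards the breaking C–O bond and the π-donating silyloxyaryl ring outward, which places carboxylate and alkyne cis, and the exocyclic Z geometry is set by anti oxyargentation followed by protodemetalation with retention. The step needs 1,2- over 1,4-addition, which the hard lithium ynolate at low temperature should secure as it does with alkynoates, and 5-exo over 6-endo closure, for which silver(I) and the angle compression by the C4 aryl ring speak. It is also self-sorting, since only the isomer with carboxyl and alkyne cis can lactonise and any other isomer stays an acid that a basic wash removes.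

Step 9
Reactants: 18 tris-silyl ether of the target
Product: 19 (5Z)-4-(3-bromo-4-hydroxyphenyl)-5-[(3-bromo-4-hydroxyphenyl)methylidene]-3-[(S)-(3,5-dibromo-4-methoxyphenyl)(hydroxy)methyl]furan-2(5H)-one
Conditions: TBAF, AcOH (1:1, excess), THF, 0 °C → rt
Reagents that add atoms: none
Why: Fluoride-induced global desilylation cleaves only Si–O bonds, so the carbinol configuration, the methyl ether and the Z-alkylidene lactone should persist, and the acetic acid buffer keeps the phenoxides and the alkoxide from building up a basic medium.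

## Compound list

1 | 3-bromo-4-hydroxybenzaldehyde | O=Cc1ccc(O)c(Br)c1 | starting material
2 | 3-bromo-4-[(triisopropylsilyl)oxy]benzaldehyde | O=Cc1ccc(O[Si](C(C)C)(C(C)C)C(C)C)c(Br)c1 | intermediate
3 | diazoalkene, 1-diazo-2-{3-bromo-4-[(triisopropylsilyl)oxy]phenyl}ethene (not isolated) | [N-]=[N+]=C=Cc1ccc(O[Si](C(C)C)(C(C)C)C(C)C)c(Br)c1 | intermediate
4 | (2-bromo-4-ethynylphenoxy)triisopropylsilane | C#Cc1ccc(O[Si](C(C)C)(C(C)C)C(C)C)c(Br)c1 | intermediate
5 | lithium acetylide of 4 (not isolated) | [Li]C#Cc1ccc(O[Si](C(C)C)(C(C)C)C(C)C)c(Br)c1 | intermediate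
6 | rac-1,3-bis{3-bromo-4-[(triisopropylsilyl)oxy]phenyl}prop-2-yn-1-ol | OC(C#Cc1ccc(O[Si](C(C)C)(C(C)C)C(C)C)c(Br)c1)c1ccc(O[Si](C(C)C)(C(C)C)C(C)C)c(Br)c1 | intermediate
7 | 1,3-bis{3-bromo-4-[(triisopropylsilyl)oxy]phenyl}prop-2-yn-1-one | O=C(C#Cc1ccc(O[Si](C(C)C)(C(C)C)C(C)C)c(Br)c1)c1ccc(O[Si](C(C)C)(C(C)C)C(C)C)c(Br)c1 | intermediate
8 | 3,5-dibromo-4-methoxybenzaldehyde | COc1c(Br)cc(C=O)cc1Br | starting material
9 | ethynyltrimethylsilane | C#C[Si](C)(C)C | starting material
10 | methyl[(trimethylsilyl)ethynyl]zinc (not isolated) | C[Zn]C#C[Si](C)(C)C | intermediate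
11 | (S)-1-(3,5-dibromo-4-methoxyphenyl)-3-(trimethylsilyl)prop-2-yn-1-ol | COc1c(Br)cc([C@H](O)C#C[Si](C)(C)C)cc1Br | intermediate
12 | (R)-1-(3,5-dibromo-4-methoxyphenyl)prop-2-yn-1-ol | COc1c(Br)cc([C@H](O)C#C)cc1Br | intermediate
13 | (R)-tert-butyl{[1-(3,5-dibromo-4-methoxyphenyl)prop-2-yn-1-yl]oxy}dimethylsilane | COc1c(Br)cc([C@H](O[Si](C)(C)C(C)(C)C)C#C)cc1Br | intermediate
14 | lithium acetylide of 13 (not isolated) | COc1c(Br)cc([C@H](O[Si](C)(C)C(C)(C)C)C#C[Li])cc1Br | intermediate
15 | lithium (S)-3-[(tert-butyldimethylsilyl)oxy]-3-(3,5-dibromo-4-methoxyphenyl)prop-1-yn-1-olate (not isolated) | COc1c(Br)cc([C@H](O[Si](C)(C)C(C)(C)C)C#C[O-])cc1Br.[Li+] | intermediate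
16 | lithium 2H-oxet-4-olate (β-lactone enolate), either configuration at the ring quaternary carbon (not isolated) | COc1c(Br)cc([C@H](O[Si](C)(C)C(C)(C)C)C2=C([O-])OC2(C#Cc3ccc(O[Si](C(C)C)(C(C)C)C(C)C)c(Br)c3)c3ccc(O[Si](C(C)C)(C(C)C)C(C)C)c(Br)c3)cc1Br.[Li+] | intermediate
17 | (2Z)-2-{(S)-[(tert-butyldimethylsilyl)oxy](3,5-dibromo-4-methoxyphenyl)methyl}-3,5-bis{3-bromo-4-[(triisopropylsilyl)oxy]phenyl}pent-2-en-4-ynoic acid (not isolated) | COc1c(Br)cc([C@H](O[Si](C)(C)C(C)(C)C)/C(C(=O)O)=C(/C#Cc2ccc(O[Si](C(C)C)(C(C)C)C(C)C)c(Br)c2)c2ccc(O[Si](C(C)C)(C(C)C)C(C)C)c(Br)c2)cc1Br | intermediate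
18 | tris-silyl ether of the target, (S) at the carbinol, (5Z) | COc1c(Br)cc([C@H](O[Si](C)(C)C(C)(C)C)C2=C(c3ccc(O[Si](C(C)C)(C(C)C)C(C)C)c(Br)c3)/C(=C/c3ccc(O[Si](C(C)C)(C(C)C)C(C)C)c(Br)c3)OC2=O)cc1Br | intermediate
19 | (5Z)-4-(3-bromo-4-hydroxyphenyl)-5-[(3-bromo-4-hydroxyphenyl)methylidene]-3-[(S)-(3,5-dibromo-4-methoxyphenyl)(hydroxy)methyl]furan-2(5H)-one | COc1c(Br)cc([C@H](O)C2=C(c3ccc(O)c(Br)c3)/C(=C/c3ccc(O)c(Br)c3)OC2=O)cc1Br | target

## Step count and risks

Total step count: 9. Longest linear sequence: 6 (steps 1, 2, 3, 4, 8, 9).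

**Step 8.**
- What may go wrong:
  - The ynolate may add to the ynone in the conjugate sense.
  - The ring opening may lose its torquoselectivity, because the outward-turning aryl ring has to pass the bulky C3 substituent.
  - The silver step may drift towards 6-endo closure.
- Fallback, known chemistry only, setting out from 13 and 7 and coming back at 18:
  - Ynolate 15 is made from 13 as before (acetylide oxidation is established) but is quenched with dilute aqueous acid. The ketene is thereby hydrated to (R)-3-[(tert-butyldimethylsilyl)oxy]-3-(3,5-dibromo-4-methoxyphenyl)propanoic acid F1.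
  - Double deprotonation with LDA at −78 °C and 1,2-addition of the enediolate to 7 (Ivanov-type aldol addition) should give the 3-hydroxypent-4-ynoic acid F2 as a mixture at its two new centres.
  - Silver-catalysed 5-exo-dig lactonisation of this 4-alkynoic acid should give the (5Z)-4-hydroxy-5-benzylidene lactone F3.
  - Dehydration with MsCl/Et3N (E1cB through the lactone enolate) erases both new centres and gives 18.
  - In this order the ring is closed before the C3=C4 alkene exists, so no alkene geometry has to be controlled.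

**Step 5.**
- What may go wrong: facial selectivity may be insufficient, or an uncatalysed background addition to this electron-poor aldehyde may erode the enantiomeric purity.
- Fallback, setting out from 8 and coming back at 12:
  - Ethynylmagnesium bromide adds to 8 to give rac-1-(3,5-dibromo-4-methoxyphenyl)prop-2-yn-1-ol F4.
  - A lipase (immobilised Candida antarctica lipase B, vinyl acetate, MTBE) acylates, by the Kazlauskas rule (aryl large, ethynyl medium), the R enantiomer. This gives (R)-1-(3,5-dibromo-4-methoxyphenyl)prop-2-yn-1-yl acetate F5.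
  - The unreacted (S)-1-(3,5-dibromo-4-methoxyphenyl)prop-2-yn-1-ol F6 is separated by chromatography.
  - Methanolysis of F5 (K2CO3, MeOH) gives 12.

**Step 9.**
- What may go wrong: the hindered secondary silyl ether may cleave slowly, and forcing may then cause Z/E scrambling or solvolysis at the benzylic and allylic carbinol with loss of enantiomeric purity.
- Fallback, setting out from 12 and 7 and coming back at 19:
  - 12 is taken into the step 8 protocol without O-silylation, one more equivalent of LiHMDS holding the carbinol as its lithium alkoxide.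
  - This should give the bis(triisopropylsilyl) ether with free carbinol F7.
  - Its two aryl silyl ethers, far more fluoride-labile than an alkyl silyl ether, are cleaved with TBAF/AcOH at 0 °C within a short time to give 19.

## Further compounds

F1 | step 8 | (R)-3-[(tert-butyldimethylsilyl)oxy]-3-(3,5-dibromo-4-methoxyphenyl)propanoic acid | COc1c(Br)cc([C@H](O[Si](C)(C)C(C)(C)C)CC(=O)O)cc1Br
F2 | step 8 | 2-{[(tert-butyldimethylsilyl)oxy](3,5-dibromo-4-methoxyphenyl)methyl}-3-hydroxy-3,5-bis{3-bromo-4-[(triisopropylsilyl)oxy]phenyl}pent-4-ynoic acid, carbinol centre as in 13, mixture at C2 and C3 | COc1c(Br)cc([C@H](O[Si](C)(C)C(C)(C)C)C(C(=O)O)C(O)(C#Cc2ccc(O[Si](C(C)C)(C(C)C)C(C)C)c(Br)c2)c2ccc(O[Si](C(C)C)(C(C)C)C(C)C)c(Br)c2)cc1Br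
F3 | step 8 | (5Z)-4-hydroxy-5-benzylidene-dihydrofuran-2(3H)-one analogue of 18, carbinol centre as in 13, mixture at C3 and C4 | COc1c(Br)cc([C@H](O[Si](C)(C)C(C)(C)C)C2C(=O)O/C(=C\c3ccc(O[Si](C(C)C)(C(C)C)C(C)C)c(Br)c3)C2(O)c3ccc(O[Si](C(C)C)(C(C)C)C(C)C)c(Br)c3)cc1Br
F4 | step 5 | rac-1-(3,5-dibromo-4-methoxyphenyl)prop-2-yn-1-ol | COc1c(Br)cc(C(O)C#C)cc1Br
F5 | step 5 | (R)-1-(3,5-dibromo-4-methoxyphenyl)prop-2-yn-1-yl acetate | COc1c(Br)cc([C@H](OC(C)=O)C#C)cc1Br
F6 | step 5 | (S)-1-(3,5-dibromo-4-methoxyphenyl)prop-2-yn-1-ol | COc1c(Br)cc([C@@H](O)C#C)cc1Br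
F7 | step 9 | bis(triisopropylsilyl) ether of 19 with free (S)-carbinol, (5Z) | COc1c(Br)cc([C@H](O)C2=C(c3ccc(O[Si](C(C)C)(C(C)C)C(C)C)c(Br)c3)/C(=C/c3ccc(O[Si](C(C)C)(C(C)C)C(C)C)c(Br)c3)OC2=O)cc1Br
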